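(All constants are assumed; the run is a simulation.)

I froze Q.

| flask | L | Q | time | remark |
|---|---|---|---|---|
| Sunday's | 0.20 M | 0.220 M | 20 h | everything together in a closed stirred flask, run for 20 h |
| Tuesday's | 0.20 M | 0.220 M (fed, over 20.0 h) | 20 h | a stirred flask in which Q is dosed at a steady rate over 20.0 h without added volume, worked up at 20 h |
| Saturday's | 0.20 M (fed, over 20.0 h) | 0.220 M | 20 h | a stirred flask in which L is dosed at a steady rate over 20.0 h without added volume, worked up at 20 h |
| Monday's | 0.20 M | 0.220 M |  | a single well-mixed tank run continuously and read at steady state, 20 h in it on average |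

    L + Q ⇌ L.Q (K1 = 5.1 L mol⁻¹, k1 = 0.052 L mol⁻¹ min⁻¹)
    Q + X → Q.X (k2 = 0.0056 L mol⁻¹ min⁻¹)
    Q.X → J (k3 = 4.6 × 10⁻⁴ min⁻¹)
    E → X (k4 = 0.0019 min⁻¹)
    L.Q → D (k5 = 5.4 × 10⁻⁴ min⁻¹)
    L → E (k6 = 0.0016 min⁻¹)

- the stated concentrations are those of everything mixed, before any reaction; amounts are the same in each set-up
- the feed brings no volume worth counting
- run time (Sunday's): 20 h

1. order of the set-ups by the share of J in all that became J or D, at the outlet or at the end, highest first (Sunday's / Tuesday's / Saturday's / Monday's)
2. share of J in all that became J or D, at the outlet or at the end, Sunday's
3. share of J in all that became J or D, at the outlet or at the end, Tuesday's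
4. share of J in all that became J or D, at the outlet or at the end, Saturday's
5. share of J in all that became J or D, at the outlet or at the end, Monday's

L had two exits: free L went to E, and bound L.Q went to D. In Sunday's, binding had a half-life of 1.0 h (forward step alone, as charged), shorter than the 7.2 h of L going to E, so I held L and L.Q at equilibrium. I carried that equilibrium over to Monday's tank as an assumption and set cQ there at the charge of Q less half the charge of L, which gave 0.120 M. The split, the rate of L.Q to D over the rate of L to E at that equilibrium, a selectivity factor, came to 0.207.

I reckoned Monday's tank, and no further. Each stage of the chain through E, X and Q.X passed on a over one plus a, where a was the stage's rate times the average stay of 20 h. Together the stages passed 0.110. Pass against split gave Monday's share of J as 34.8%.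

The forecast gave the order Monday's > Tuesday's > Sunday's > Saturday's, with 15% for Sunday's, 24% for Tuesday's, 7% for Saturday's and 36.5% for Monday's. My figure for Monday's stood below its figure. Its ground was this: “J needs the slow chain L→E→X→Q.X→J to run its course”.

The simulation gave Monday's > Tuesday's > Sunday's > Saturday's, the forecast's order, with 13.6% for Sunday's, 26.1% for Tuesday's, 5.92% for Saturday's and 36.4% for Monday's.

Q.X had a half-life of 25 h by its own step, longer than Monday's average stay of 20 h, and Monday's outlet read J over D as 0.572, where pass over split had given 0.531. If every L reaching E ended as J, the split, with cQ held at 0.120 M, would put the share of J at 82.9%; Saturday's, at 5.92% after 20 h, read 78.7% after 200 h.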